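**Plan**

- Retrosynthetic cuts, in order (flavone numbering): C3–I to C3–H; O1–C2 of ring C (demethylative iodocyclisation of an ortho-methoxyaryl ynone); C4–C4a and C3–C4 (carbonylative Sonogashira coupling on an aryl iodide); the C–I bond on ring A; the C8–butenolide bond (Negishi coupling).
- Enabling feature: C8 of ring A lies between O1 and the C7 methoxy oxygen. Ring A can therefore be carried as a mirror-symmetric 2-substituted 1,3-dimethoxybenzene whose two free activated positions are equivalent, and the methoxy group that ends up next to the ynone becomes O1.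
- Forward order: the preformed butenolide ring is joined to lithiated 1,3-dimethoxybenzene, ring A is iodinated and carbonylatively alkynylated (which brings in ring B), ring C closes in the key step, and the iodine is then removed.
- Stereochemistry: the target has no stereocentre, so only regio- and site-selectivity need control, and both follow from the symmetry of ring A.

Key step: step 5

Remark: 5,5-dimethylfuran-2(5H)-one, 1,3-dimethoxybenzene and phenylacetylene are taken as commercial. The only stereocentres in the route are those of the transient racemic dibromide 2, and they are destroyed in the same step.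

**Route**

Step 1
Reactants: 1 5,5-dimethylfuran-2(5H)-one
Product: 3 3-bromo-5,5-dimethylfuran-2(5H)-one, via dibromolactone 2 (not isolated)
Conditions: Br2, CHCl3, reflux; then Et3N, 0 °C
Reagents that add atoms: bromine, BrBr
Why: Bromination–dehydrobromination: anti addition of Br2 to the conjugated alkene gives the trans-dibromide 2, and Et3N removes the acidic C3 proton with loss of the C4 bromide (E1cB-type), which leaves bromine at the α position.

Step 2
Reactants: 4 1,3-dimethoxybenzene; 3 3-bromo-5,5-dimethylfuran-2(5H)-one
Product: 7 3-(2,6-dimethoxyphenyl)-5,5-dimethylfuran-2(5H)-one, via 2,6-dimethoxyphenyllithium 5 (not isolated), via arylzinc chloride 6 (not isolated)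
Conditions: n-BuLi, THF, 0 °C to rt; ZnCl2, THF, 0 °C to rt; then 3, Pd(OAc)2 (cat.), SPhos (cat.), THF, 50 °C
Reagents that add atoms: none
Why: Directed ortho-lithiation of 4 occurs between the two methoxy groups, transmetalation to zinc gives a lactone-tolerant nucleophile, and Negishi cross-coupling with the α-bromoenoate 3 under a bulky biarylphosphine ligand (suited to doubly ortho-substituted arylzinc reagents) should form the aryl–butenolide bond.

Step 3
Reactants: 7 3-(2,6-dimethoxyphenyl)-5,5-dimethylfuran-2(5H)-one
Product: 8 3-(3-iodo-2,6-dimethoxyphenyl)-5,5-dimethylfuran-2(5H)-one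
Conditions: NIS (1.05 equiv), TFA (cat.), MeCN, rt
Reagents that add atoms: N-iodosuccinimide, O=C1CCC(=O)N1I
Why: Electrophilic aromatic iodination: each of the two equivalent free positions of ring A is ortho to one methoxy group and para to the other, so a single mono-iodide is expected with one equivalent of NIS, and the electron-poor butenolide alkene should not react.

Step 4
Reactants: 8 3-(3-iodo-2,6-dimethoxyphenyl)-5,5-dimethylfuran-2(5H)-one; 9 phenylacetylene
Product: 10 1-[3-(5,5-dimethyl-2-oxo-2,5-dihydrofuran-3-yl)-2,4-dimethoxyphenyl]-3-phenylprop-2-yn-1-one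
Conditions: CO (1 atm), PdCl2(PPh3)2 (cat.), CuI (cat.), Et3N, THF, rt
Reagents that add atoms: carbon monoxide, [C-]#[O+]
Why: Carbonylative Sonogashira coupling: zerovalent palladium inserts into the C–I bond of 8, CO insertion into the electron-rich arylpalladium gives an acylpalladium species, and alkynyl transfer from the copper acetylide of 9 followed by reductive elimination should form the ynone while Et3N takes up HI.

Step 5
Reactants: 10 1-[3-(5,5-dimethyl-2-oxo-2,5-dihydrofuran-3-yl)-2,4-dimethoxyphenyl]-3-phenylprop-2-yn-1-one
Product: 12 8-(5,5-dimethyl-2-oxo-2,5-dihydrofuran-3-yl)-3-iodo-7-methoxy-2-phenyl-4H-chromen-4-one, via oxonium chloride 11 (not isolated)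
Conditions: ICl (1.2 equiv), CH2Cl2, −78 °C
Reagents that add atoms: iodine monochloride, ClI
Why: ICl transfers iodonium to the triple bond of 10, and the oxygen of the methoxy group ortho to the acyl group attacks the alkyne carbon β to the carbonyl (the future C2) anti to iodine, which forms O1–C2 and gives oxonium chloride 11; chloride then removes the O-methyl group by SN2 displacement and releases the neutral 3-iodochromone 12. The closest known reaction type is the ICl-induced demethylative iodocyclisation of 1-(2-methoxyaryl)alk-2-yn-1-ones to 3-iodochromones, a class to which 10 belongs. Ring C closes in the 6-endo-dig mode, because the ynone is polarised so that the positive charge of the iodonium ion develops at the phenyl-bearing β carbon, whereas 5-exo-dig closure would require attack at the α carbon. No stereocentre is formed. The step needs site selectivity between the two methoxy groups and chemoselectivity for the alkyne: only the methoxy group next to the ketone can reach the alkyne, the other one sits para to the acyl group and is kept as the C7 methoxy group, and the acyl-deactivated ring A and the electron-poor, hindered butenolide alkene should not compete for ICl at −78 °C.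

Step 6
Reactants: 12 8-(5,5-dimethyl-2-oxo-2,5-dihydrofuran-3-yl)-3-iodo-7-methoxy-2-phenyl-4H-chromen-4-one
Product: 13 8-(5,5-dimethyl-2-oxo-2,5-dihydrofuran-3-yl)-7-methoxy-2-phenyl-4H-chromen-4-one
Conditions: Pd(PPh3)4 (cat.), HCO2Na, DMF, 90 °C
Reagents that add atoms: none
Why: Palladium-catalysed formate hydrodehalogenation: oxidative addition of zerovalent palladium into the C3–I bond, exchange of iodide for formate, loss of CO2 to a palladium hydride and C–H reductive elimination should replace iodine by hydrogen, while the butenolide C–O bond lies in the nodal plane of its alkene and is not expected to ionise.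

**Compound list**

1 | 5,5-dimethylfuran-2(5H)-one | CC1(C)C=CC(=O)O1 | starting material
2 | trans-3,4-dibromo-5,5-dimethyloxolan-2-one (racemic; the (3S,4S) enantiomer is drawn) | CC1(C)OC(=O)[C@H](Br)[C@H]1Br | intermediate
3 | 3-bromo-5,5-dimethylfuran-2(5H)-one | CC1(C)OC(=O)C(Br)=C1 | intermediate
4 | 1,3-dimethoxybenzene | COc1cccc(OC)c1 | starting material
5 | 2,6-dimethoxyphenyllithium | COc1cccc(OC)c1[Li] | intermediate
6 | (2,6-dimethoxyphenyl)zinc chloride | COc1cccc(OC)c1[Zn]Cl | intermediate
7 | 3-(2,6-dimethoxyphenyl)-5,5-dimethylfuran-2(5H)-one | COc1cccc(OC)c1C1=CC(C)(C)OC1=O | intermediate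
8 | 3-(3-iodo-2,6-dimethoxyphenyl)-5,5-dimethylfuran-2(5H)-one | COc1ccc(I)c(OC)c1C1=CC(C)(C)OC1=O | intermediate
9 | phenylacetylene | C#Cc1ccccc1 | starting material
10 | 1-[3-(5,5-dimethyl-2-oxo-2,5-dihydrofuran-3-yl)-2,4-dimethoxyphenyl]-3-phenylprop-2-yn-1-one | COc1ccc(C(=O)C#Cc2ccccc2)c(OC)c1C1=CC(C)(C)OC1=O | intermediate
11 | 8-(5,5-dimethyl-2-oxo-2,5-dihydrofuran-3-yl)-3-iodo-7-methoxy-1-methyl-4-oxo-2-phenyl-4H-chromen-1-ium chloride | C[O+]1C(c2ccccc2)=C(I)C(=O)c2ccc(OC)c(C3=CC(C)(C)OC3=O)c21.[Cl-] | intermediate
12 | 8-(5,5-dimethyl-2-oxo-2,5-dihydrofuran-3-yl)-3-iodo-7-methoxy-2-phenyl-4H-chromen-4-one | COc1ccc2c(=O)c(I)c(-c3ccccc3)oc2c1C1=CC(C)(C)OC1=O | intermediate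
13 | 8-(5,5-dimethyl-2-oxo-2,5-dihydrofuran-3-yl)-7-methoxy-2-phenyl-4H-chromen-4-one | COc1ccc2c(=O)cc(-c3ccccc3)oc2c1C1=CC(C)(C)OC1=O | target

**Step count and risks**

Total step count: 6. Longest linear sequence: 6 steps (1 to 13 through steps 1–6; 4 and 9 enter as commercial partners).

Steps most likely to fail:

Step 4. The direct, non-carbonylative alkynylation of the aryl iodide may outrun CO insertion, and copper-mediated oxidative dimerisation of the alkyne may consume 9. The fallback sets out from 7 and installs the carbonyl carbon first. Rieche formylation (Cl2CHOMe, TiCl4, CH2Cl2, 0 °C) at either of the two equivalent positions should give 3-(5,5-dimethyl-2-oxo-2,5-dihydrofuran-3-yl)-2,4-dimethoxybenzaldehyde F1. Deprotonation of 9 with n-BuLi in THF at −78 °C gives lithium phenylacetylide F2, which should add to the aldehyde of F1 at −78 °C faster than to the hindered lactone. This gives racemic 3-[3-(1-hydroxy-3-phenylprop-2-yn-1-yl)-2,6-dimethoxyphenyl]-5,5-dimethylfuran-2(5H)-one F3 after NH4Cl work-up. Oxidation with MnO2 in CH2Cl2 at rt comes back to the route at 10, so that 8 is not needed.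

Step 5. Electrophilic iodination of ring A, or plain addition of ICl across the triple bond without ring closure, may compete with the cyclisation. The fallback sets out from 10 and separates demethylation from ring closure. BCl3 in CH2Cl2 at −78 °C, chelated by the ketone, should cleave only the neighbouring methoxy group. This gives 1-[3-(5,5-dimethyl-2-oxo-2,5-dihydrofuran-3-yl)-2-hydroxy-4-methoxyphenyl]-3-phenylprop-2-yn-1-one F4. Treatment with catalytic DMAP in DMF at rt should then close ring C by 6-endo oxa-Michael addition. The fallback comes back to the route at 13, which makes step 6 unnecessary.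

Step 2. Transmetalation of the doubly ortho-substituted arylzinc reagent may be slow, and reductive loss of bromine from 3 may then take over. The fallback sets out from 4 and builds the butenolide on the arene instead of coupling it. Lithiation as in step 2 gives 5, which is added to excess diethyl oxalate in THF at −78 °C to give ethyl (2,6-dimethoxyphenyl)(oxo)acetate F5. Addition of 2-methylprop-1-enylmagnesium bromide to the ketone in THF at −78 °C gives racemic ethyl 2-(2,6-dimethoxyphenyl)-2-hydroxy-4-methylpent-3-enoate F6. Heating with TsOH in toluene at 80 °C should ionise the tertiary allylic alcohol, transpose oxygen to the dimethyl-substituted terminus and lactonise with loss of ethanol. The fallback comes back to the route at 7, so that 1 and 3 are not needed.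

Further compounds
F1 | step 4 | 3-(5,5-dimethyl-2-oxo-2,5-dihydrofuran-3-yl)-2,4-dimethoxybenzaldehyde | COc1ccc(C=O)c(OC)c1C1=CC(C)(C)OC1=O
F2 | step 4 | lithium phenylacetylide | [Li]C#Cc1ccccc1
F3 | step 4 | 3-[3-(1-hydroxy-3-phenylprop-2-yn-1-yl)-2,6-dimethoxyphenyl]-5,5-dimethylfuran-2(5H)-one (racemic) | COc1ccc(C(O)C#Cc2ccccc2)c(OC)c1C1=CC(C)(C)OC1=O
F4 | step 5 | 1-[3-(5,5-dimethyl-2-oxo-2,5-dihydrofuran-3-yl)-2-hydroxy-4-methoxyphenyl]-3-phenylprop-2-yn-1-one | COc1ccc(C(=O)C#Cc2ccccc2)c(O)c1C1=CC(C)(C)OC1=O
F5 | step 2 | ethyl (2,6-dimethoxyphenyl)(oxo)acetate | CCOC(=O)C(=O)c1c(OC)cccc1OC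
F6 | step 2 | ethyl 2-(2,6-dimethoxyphenyl)-2-hydroxy-4-methylpent-3-enoate (racemic) | CCOC(=O)C(O)(C=C(C)C)c1c(OC)cccc1OC
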